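**Plan**

1. Retrosynthesis: the C15 isobutyrate and the C17 ester are opened last. Ring B is a cyclohexene (C5–C10) whose C7=C8 alkene lies one position from a Diels–Alder retron. With the alkene at C6=C7, ring B is cut at C5–C10 and C8–C9, and this opens ring A as well, because the C9=C10 alkene is tied to the C5=C6–C7=C8 dienoate through the C1–C4 chain.
2. The open chain is cut at C5=C6 (vinylogous Horner–Wadsworth–Emmons), at C3–C4 (aldol with an isobutyrate enolate equivalent) and at the terminal alkene of (2E,6E)-farnesol, which supplies C1–C3, C9–C16 and C20.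
3. Forward: linear chain assembly from farnesol (steps 1–8), both rings in one cycloaddition (step 9), alkene shift to C7=C8 (step 10), removal of a helper oxygen at C3 (steps 11–13), adjustment of the two chain ends (steps 14–16).
4. Stereochemistry: a reagent-controlled aldol sets a temporary (3S)-silyloxy centre. In the cycloaddition the E geometry of C9=C10 fixes C9 against C10, the tether-exo chair gives the trans fusion at C5, and the equatorial C3 group selects the face. The 13E alkene comes from farnesol, and the C3 oxygen is deleted by radical deoxygenation.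

Key step: step 9

Numbering: atom numbers C1–C20 are the labdane numbers of the target and are used for the open-chain precursors too.
Assumption: the oxazaborolidinone from N-tosyl-D-valine is taken to give the (3S)-aldol from an unbranched aldehyde, by analogy with related aldehydes; the configuration of 8 would be checked through its MTPA esters, and the L-valine reagent would be used instead if the sense were opposite.

**Step 1**
Reactants: 1 (2E,6E)-farnesol
Product: 2 (2E,6E)-farnesyl tert-butyldiphenylsilyl ether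
Conditions: tBuPh2SiCl, imidazole, DMF, 0 °C to rt
Reagents that add atoms: tert-butyldiphenylsilyl chloride, CC(C)(C)[Si](Cl)(c1ccccc1)c1ccccc1
Why: Silyl ether protection of the primary allylic alcohol gives a group that should survive every step up to the fluoride treatment in step 14.

**Step 2**
Reactants: 2 (2E,6E)-farnesyl tert-butyldiphenylsilyl ether
Product: 4 racemic terminal (10,11) epoxide of 2, via bromohydrin 3 (not isolated)
Conditions: NBS, THF/H2O, 0 °C; then K2CO3, MeOH, rt
Reagents that add atoms: water, O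
Why: Bromohydrin formation in aqueous THF is selective for the terminal trisubstituted alkene of farnesyl derivatives and base closes the epoxide by intramolecular Williamson displacement; the new centre is racemic and is destroyed in step 3.

**Step 3**
Reactants: 4 racemic terminal epoxide
Product: 5 (4E,8E)-10-[(tert-butyldiphenylsilyl)oxy]-4,8-dimethyldeca-4,8-dienal
Conditions: H5IO6, THF/Et2O, 0 °C
Reagents that add atoms: none
Why: Periodic acid hydrolyses the epoxide and cleaves the resulting glycol to the aldehyde and acetone without touching the two remaining alkenes or the silyl ether.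

**Step 4**
Reactants: 5 aldehyde; 6 (1-methoxy-2-methylprop-1-enyloxy)trimethylsilane (commercial silyl ketene acetal of methyl isobutyrate)
Product: 8 methyl (3S,6E,10E)-12-[(tert-butyldiphenylsilyl)oxy]-3-hydroxy-2,2,6,10-tetramethyldodeca-6,10-dienoate, via trimethylsilyl ether 7 (not isolated)
Conditions: N-tosyl-D-valine, BH3·THF, CH2Cl2, 0 °C to rt; then 5, 6, −78 °C; then 1 M HCl, THF, 0 °C
Reagents that add atoms: none
Why: Enantioselective Mukaiyama aldol addition promoted by a stoichiometric valine-derived N-tosyl oxazaborolidinone is well established for this ketene acetal with unbranched aldehydes; the boron-bound aldehyde is attacked on one face only, which sets C3 as S.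

**Step 5**
Reactants: 8 hydroxy ester
Product: 9 methyl (3S,6E,10E)-12-[(tert-butyldiphenylsilyl)oxy]-2,2,6,10-tetramethyl-3-[(triethylsilyl)oxy]dodeca-6,10-dienoate
Conditions: Et3SiOTf, 2,6-lutidine, CH2Cl2, −78 to 0 °C
Reagents that add atoms: triethylsilyl trifluoromethanesulfonate, CC[Si](CC)(CC)OS(=O)(=O)C(F)(F)F
Why: A silyl triflate with a hindered base silylates the hindered secondary alcohol, and the triethylsilyl group can later be removed while the tert-butyldiphenylsilyl ether stays.

**Step 6**
Reactants: 9 silylated ester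
Product: 10 (3S,6E,10E)-12-[(tert-butyldiphenylsilyl)oxy]-2,2,6,10-tetramethyl-3-[(triethylsilyl)oxy]dodeca-6,10-dien-1-ol
Conditions: iBu2AlH (2.5 equiv), CH2Cl2, −78 to −40 °C; aq. KNaC4H4O6 work-up
Reagents that add atoms: none
Why: Full hydride reduction of the neopentyl ester to the primary alcohol is chosen because stopping at the aldehyde is unreliable for so hindered an ester.

**Step 7**
Reactants: 10 primary alcohol
Product: 11 (3S,6E,10E)-12-[(tert-butyldiphenylsilyl)oxy]-2,2,6,10-tetramethyl-3-[(triethylsilyl)oxy]dodeca-6,10-dienal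
Conditions: nPr4N[RuO4] (5 mol%), N-methylmorpholine N-oxide, 4 Å molecular sieves, CH2Cl2, rt
Reagents that add atoms: none
Why: Perruthenate-catalysed oxidation of the primary alcohol gives an aldehyde that has no α-hydrogen and therefore can neither enolise nor lose the β-silyloxy group.

**Step 8**
Reactants: 11 aldehyde; 12 triethyl 4-phosphonocrotonate
Product: 14 ethyl (2E,4E,7S,10E,14E)-16-[(tert-butyldiphenylsilyl)oxy]-6,6,10,14-tetramethyl-7-[(triethylsilyl)oxy]hexadeca-2,4,10,14-tetraenoate, via lithiated phosphonate 13 (not isolated)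
Conditions: LiN(SiMe3)2, THF, −78 °C; then 11, −78 to 0 °C
Reagents that add atoms: none
Why: Vinylogous Horner–Wadsworth–Emmons olefination through the carbon next to phosphorus gives the (2E,4E)-dienoate, and the hindered, non-enolisable aldehyde favours the E alkene at C5=C6.

**Step 9**
Reactants: 14 tetraenoate
Product: 15 ethyl 15-[(tert-butyldiphenylsilyl)oxy]-3β-[(triethylsilyl)oxy]labda-6,13E-dien-17-oate (trans-fused; 5α-H, 8α-H with the ester β, 9α-H, 10β-methyl)
Conditions: toluene (0.01 M), BHT (5 mol%), sealed tube, 200 °C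
Reagents that add atoms: none
Why: Concerted, suprafacial thermal [4+2] cycloaddition between the (2E,4E)-dienoate C5=C6–C7=C8 and the unactivated C9=C10 alkene, the closest known reaction type being the thermal type 1 intramolecular Diels–Alder reaction of 1,7,9-decatrienes with an ester on the diene terminus; since the ester activates little, the drive comes from the four-carbon tether, the Thorpe–Ingold effect of the C4 gem-dimethyl group and the absence of allylic hydrogen on the diene, which excludes [1,5]-hydrogen shifts. Ring B is closed directly as the new cyclohexene by the C5–C10 and C8–C9 bonds, and ring A is closed in the same event through the C1–C4 tether as a six-membered ring fused to ring B at C5–C10. C9 and C10 are fixed relative to each other by the E geometry of C9=C10 (C20 methyl and C11 end up cis), and C8 is fixed relative to C5 by the E,E geometry of the diene (ester and C4 cis on ring B), although C8 is erased again in step 10. C5 relative to C10 (trans fusion) requires the tether-exo chair, in which only the C10 methyl stands axial beside the axial C4 methyl as in every labdane, whereas the tether-endo alternatives must also place the reacting carbon C9 or the diene carbon C6 axial and carry the gauche strain of a cis-decalin, so the exo chair should be favoured. The absolute sense at C5, C9 and C10 is relayed from C3, whose silyloxy group takes the equatorial position of that chair and so selects the diene face that leads to the 5α-H, 10β-methyl skeleton. The step thus needs exo-tether over endo-tether closure and one diene face over the other, and neither has to be complete, because all four possible adducts are diastereomers that would be separated here or as the alcohols after step 11, so that the enantiomeric purity stays that set in step 4.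

**Step 10**
Reactants: 15 cycloadduct
Product: 16 ethyl 15-[(tert-butyldiphenylsilyl)oxy]-3β-[(triethylsilyl)oxy]labda-7,13E-dien-17-oate
Conditions: DBU, toluene, 60 °C
Reagents that add atoms: none
Why: Base-mediated alkene isomerisation: DBU removes the C8 hydrogen, which is both α to the ester and allylic, and the dienolate is reprotonated at C6 to give the conjugated trisubstituted enoate as the thermodynamic isomer, while the C9 hydrogen is not acidified.

**Step 11**
Reactants: 16 conjugated ester
Product: 17 ethyl 15-[(tert-butyldiphenylsilyl)oxy]-3β-hydroxylabda-7,13E-dien-17-oate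
Conditions: PPTS (0.2 equiv), EtOH, 45 °C
Reagents that add atoms: none
Why: Mild acid-catalysed ethanolysis cleaves a triethylsilyl ether much faster than a tert-butyldiphenylsilyl ether, and ethanol cannot scramble the ethyl ester.

**Step 12**
Reactants: 17 3β-alcohol
Product: 20 O-[3β-labdanyl] S-methyl dithiocarbonate of 17 (xanthate), via sodium alkoxide 18 (not isolated), via sodium xanthate 19 (not isolated)
Conditions: NaN(SiMe3)2, THF, −78 °C; CS2, −78 to 0 °C; then MeI, 0 °C to rt
Reagents that add atoms: carbon disulfide, S=C=S; iodomethane, CI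
Why: Xanthate formation is the standard way to activate hindered 3β-hydroxy-4,4-dimethyl terpenoids, and one equivalent of amide base at low temperature deprotonates the alcohol well before the enoate.

**Step 13**
Reactants: 20 xanthate
Product: 21 ethyl 15-[(tert-butyldiphenylsilyl)oxy]labda-7,13E-dien-17-oate
Conditions: Bu3SnH, AIBN, toluene, 100 °C
Reagents that add atoms: none
Why: Barton–McCombie deoxygenation: the stannyl radical adds to the thiocarbonyl group, β-scission gives the secondary C3 radical, which has no alkene within reach and is reduced by the tin hydride, so the helper stereocentre disappears.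

**Step 14**
Reactants: 21 deoxygenated ester
Product: 22 ethyl 15-hydroxylabda-7,13E-dien-17-oate
Conditions: Bu4NF, THF, 0 °C to rt
Reagents that add atoms: none
Why: Fluoride cleaves the remaining silyl ether; it is removed before the ester hydrolysis because hot hydroxide can attack a tert-butyldiphenylsilyl ether in an uncontrolled way.

**Step 15**
Reactants: 22 hydroxy ester
Product: 24 15-hydroxylabda-7,13E-dien-17-oic acid, via lithium carboxylate 23 (not isolated)
Conditions: LiOH·H2O (excess), THF/EtOH/H2O, 60 °C; then 1 M HCl to pH 3, 0 °C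
Reagents that add atoms: lithium hydroxide, [Li+].[OH-]
Why: Saponification of the hindered conjugated ethyl ester by acyl–oxygen cleavage needs excess hydroxide and warming, which the free allylic alcohol and the conjugated alkene should tolerate.

**Step 16**
Reactants: 24 hydroxy acid
Product: 26 15-(isobutyryloxy)labda-7,13E-dien-17-oic acid, (5S,9R,10S), the target CNP0191003.1, via mixed anhydride 25 (not isolated)
Conditions: (iPrCO)2O (3 equiv), pyridine, DMAP (0.1 equiv), CH2Cl2, 0 °C to rt; then H2O/THF, rt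
Reagents that add atoms: isobutyric anhydride, CC(C)C(=O)OC(=O)C(C)C
Why: DMAP-catalysed acylation esterifies the primary allylic alcohol, as in the O-acylation of hindered hydroxy acids, and the carboxyl group is at most turned into the mixed anhydride, which water cleaves again at the unhindered isobutyryl carbonyl.

**Compound list**

1 | (2E,6E)-farnesol | CC(C)=CCC/C(C)=C/CC/C(C)=C/CO | starting material
2 | (2E,6E)-farnesyl tert-butyldiphenylsilyl ether | CC(C)=CCC/C(C)=C/CC/C(C)=C/CO[Si](c1ccccc1)(c1ccccc1)C(C)(C)C | intermediate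
3 | (6E,10E)-3-bromo-12-[(tert-butyldiphenylsilyl)oxy]-2,6,10-trimethyldodeca-6,10-dien-2-ol, racemic bromohydrin | CC(C)(O)C(Br)CC/C(C)=C/CC/C(C)=C/CO[Si](c1ccccc1)(c1ccccc1)C(C)(C)C | intermediate (not isolated)
4 | tert-butyl{[(2E,6E)-9-(3,3-dimethyloxiran-2-yl)-3,7-dimethylnona-2,6-dien-1-yl]oxy}diphenylsilane, racemic | CC1(C)OC1CC/C(C)=C/CC/C(C)=C/CO[Si](c1ccccc1)(c1ccccc1)C(C)(C)C | intermediate
5 | (4E,8E)-10-[(tert-butyldiphenylsilyl)oxy]-4,8-dimethyldeca-4,8-dienal | O=CCC/C(C)=C/CC/C(C)=C/CO[Si](c1ccccc1)(c1ccccc1)C(C)(C)C | intermediate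
6 | (1-methoxy-2-methylprop-1-enyloxy)trimethylsilane | COC(O[Si](C)(C)C)=C(C)C | starting material
7 | trimethylsilyl ether of 8 | COC(=O)C(C)(C)[C@@H](O[Si](C)(C)C)CC/C(C)=C/CC/C(C)=C/CO[Si](c1ccccc1)(c1ccccc1)C(C)(C)C | intermediate (not isolated)
8 | methyl (3S,6E,10E)-12-[(tert-butyldiphenylsilyl)oxy]-3-hydroxy-2,2,6,10-tetramethyldodeca-6,10-dienoate | COC(=O)C(C)(C)[C@@H](O)CC/C(C)=C/CC/C(C)=C/CO[Si](c1ccccc1)(c1ccccc1)C(C)(C)C | intermediate
9 | methyl (3S,6E,10E)-12-[(tert-butyldiphenylsilyl)oxy]-2,2,6,10-tetramethyl-3-[(triethylsilyl)oxy]dodeca-6,10-dienoate | COC(=O)C(C)(C)[C@@H](O[Si](CC)(CC)CC)CC/C(C)=C/CC/C(C)=C/CO[Si](c1ccccc1)(c1ccccc1)C(C)(C)C | intermediate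
10 | (3S,6E,10E)-12-[(tert-butyldiphenylsilyl)oxy]-2,2,6,10-tetramethyl-3-[(triethylsilyl)oxy]dodeca-6,10-dien-1-ol | OCC(C)(C)[C@@H](O[Si](CC)(CC)CC)CC/C(C)=C/CC/C(C)=C/CO[Si](c1ccccc1)(c1ccccc1)C(C)(C)C | intermediate
11 | (3S,6E,10E)-12-[(tert-butyldiphenylsilyl)oxy]-2,2,6,10-tetramethyl-3-[(triethylsilyl)oxy]dodeca-6,10-dienal | O=CC(C)(C)[C@@H](O[Si](CC)(CC)CC)CC/C(C)=C/CC/C(C)=C/CO[Si](c1ccccc1)(c1ccccc1)C(C)(C)C | intermediate
12 | triethyl 4-phosphonocrotonate | CCOC(=O)/C=C/CP(=O)(OCC)OCC | starting material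
13 | lithium salt of 12 (phosphonate-stabilised allyl anion) | CCOC(=O)/C=C/[CH-]P(=O)(OCC)OCC.[Li+] | intermediate (not isolated)
14 | ethyl (2E,4E,7S,10E,14E)-16-[(tert-butyldiphenylsilyl)oxy]-6,6,10,14-tetramethyl-7-[(triethylsilyl)oxy]hexadeca-2,4,10,14-tetraenoate | CCOC(=O)/C=C/C=C/C(C)(C)[C@@H](O[Si](CC)(CC)CC)CC/C(C)=C/CC/C(C)=C/CO[Si](c1ccccc1)(c1ccccc1)C(C)(C)C | intermediate
15 | ethyl 15-[(tert-butyldiphenylsilyl)oxy]-3β-[(triethylsilyl)oxy]labda-6,13E-dien-17-oate (5α-H, 8α-H, 9α-H, 10β-methyl) | C/C(=C\CO[Si](c1ccccc1)(c1ccccc1)C(C)(C)C)CC[C@H]1[C@@H](C(=O)OCC)C=C[C@H]2C(C)(C)[C@@H](O[Si](CC)(CC)CC)CC[C@]12C | intermediate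
16 | ethyl 15-[(tert-butyldiphenylsilyl)oxy]-3β-[(triethylsilyl)oxy]labda-7,13E-dien-17-oate | C/C(=C\CO[Si](c1ccccc1)(c1ccccc1)C(C)(C)C)CC[C@H]1C(C(=O)OCC)=CC[C@H]2C(C)(C)[C@@H](O[Si](CC)(CC)CC)CC[C@]12C | intermediate
17 | ethyl 15-[(tert-butyldiphenylsilyl)oxy]-3β-hydroxylabda-7,13E-dien-17-oate | C/C(=C\CO[Si](c1ccccc1)(c1ccccc1)C(C)(C)C)CC[C@H]1C(C(=O)OCC)=CC[C@H]2C(C)(C)[C@@H](O)CC[C@]12C | intermediate
18 | sodium 3β-alkoxide of 17 | C/C(=C\CO[Si](c1ccccc1)(c1ccccc1)C(C)(C)C)CC[C@H]1C(C(=O)OCC)=CC[C@H]2C(C)(C)[C@@H]([O-])CC[C@]12C.[Na+] | intermediate (not isolated)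
19 | sodium O-(3β-labdanyl) dithiocarbonate of 17 | C/C(=C\CO[Si](c1ccccc1)(c1ccccc1)C(C)(C)C)CC[C@H]1C(C(=O)OCC)=CC[C@H]2C(C)(C)[C@@H](OC(=S)[S-])CC[C@]12C.[Na+] | intermediate (not isolated)
20 | ethyl 15-[(tert-butyldiphenylsilyl)oxy]-3β-{[(methylsulfanyl)carbonothioyl]oxy}labda-7,13E-dien-17-oate | C/C(=C\CO[Si](c1ccccc1)(c1ccccc1)C(C)(C)C)CC[C@H]1C(C(=O)OCC)=CC[C@H]2C(C)(C)[C@@H](OC(=S)SC)CC[C@]12C | intermediate
21 | ethyl 15-[(tert-butyldiphenylsilyl)oxy]labda-7,13E-dien-17-oate | C/C(=C\CO[Si](c1ccccc1)(c1ccccc1)C(C)(C)C)CC[C@H]1C(C(=O)OCC)=CC[C@H]2C(C)(C)CCC[C@]12C | intermediate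
22 | ethyl 15-hydroxylabda-7,13E-dien-17-oate | C/C(=C\CO)CC[C@H]1C(C(=O)OCC)=CC[C@H]2C(C)(C)CCC[C@]12C | intermediate
23 | lithium 15-hydroxylabda-7,13E-dien-17-oate | C/C(=C\CO)CC[C@H]1C(C(=O)[O-])=CC[C@H]2C(C)(C)CCC[C@]12C.[Li+] | intermediate (not isolated)
24 | 15-hydroxylabda-7,13E-dien-17-oic acid | C/C(=C\CO)CC[C@H]1C(C(=O)O)=CC[C@H]2C(C)(C)CCC[C@]12C | intermediate
25 | 15-(isobutyryloxy)labda-7,13E-dien-17-oic isobutyric anhydride | C/C(=C\COC(=O)C(C)C)CC[C@H]1C(C(=O)OC(=O)C(C)C)=CC[C@H]2C(C)(C)CCC[C@]12C | intermediate (not isolated)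
26 | (5S,9R,10S)-15-(isobutyryloxy)labda-7,13E-dien-17-oic acid | C/C(=C\COC(=O)C(C)C)CC[C@H]1C(C(=O)O)=CC[C@H]2C(C)(C)CCC[C@]12C | target

Total step count: 16. Longest linear sequence: 16 steps, from 1 to 26; 6 and 12 are bought.

**Steps most likely to fail**

Step 9. The unactivated, trisubstituted C9=C10 alkene may add too slowly for the silyl ethers and the alkenes of the chain to survive the temperature. Closure through the tether-endo chair or on the other diene face may also take so much material that too little of the wanted adduct remains after separation. The fallback changes the approach: the dienophile is activated by a formyl group at C11 on a shortened chain, and C12–C16 are attached after ring closure. It sets out from the building blocks 6 and 12, used on a geraniol-derived aldehyde in place of 5, and comes back at 15.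

- Commercial geraniol would be protected (NaH, 4-methoxybenzyl chloride) as geranyl 4-methoxybenzyl ether F1, epoxidised at the terminal alkene with mCPBA to racemic epoxide F2 and cleaved with H5IO6 to (E)-6-[(4-methoxybenzyl)oxy]-4-methylhex-4-enal F3.
- The chemistry of steps 4 to 8 would then give, in this order, trimethylsilyl ether F4 (not isolated), hydroxy ester F5, triethylsilyl ether F6, primary alcohol F7, aldehyde F8 and, with 13, dienoate F9.
- DDQ (CH2Cl2, pH 7 buffer) would free allylic alcohol F10, and MnO2 would oxidise it to trienal F11.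
- With Me2AlCl (CH2Cl2, −78 to −20 °C) the (E)-enal should add through the transition state with the formyl group endo, which is the tether-exo, trans-fused one, to give cycloadduct aldehyde F12 with the same configuration at C3, C5, C8, C9 and C10 as 15.
- Wittig methylenation (Ph3PCH3Br, KN(SiMe3)2) would give vinyl compound F13, and hydroboration with 9-BBN would give alkylborane F14 (not isolated).
- Suzuki–Miyaura coupling (PdCl2(dppf), AsPh3, Cs2CO3, DMF/H2O) of F14 with (E)-tert-butyl[(3-iodobut-2-en-1-yl)oxy]diphenylsilane F15, made from (E)-3-iodobut-2-en-1-ol and tBuPh2SiCl, would then return 15.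

Step 4. The aldol addition may give 8 with too low an enantiomeric purity, or in the opposite sense, and the whole relay of configuration in step 9 depends on this centre. The fallback replaces face selection at the aldehyde by a catalyst-controlled ketone reduction. It sets out from 8 of insufficient purity and comes back at 8: Dess–Martin oxidation (NaHCO3, CH2Cl2) would give methyl (6E,10E)-12-[(tert-butyldiphenylsilyl)oxy]-2,2,6,10-tetramethyl-3-oxododeca-6,10-dienoate F16. Corey–Bakshi–Shibata reduction with the (R)-2-methyl oxazaborolidine and catecholborane (toluene, −78 °C), in which the quaternary carbon acts as the large group, should return (3S)-8.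

Step 15. Hydrolysis of the hindered conjugated ester may stall, or the forcing base may move the alkene out of conjugation. The fallback avoids attack at the ester carbonyl by hydroxide altogether. It sets out from 21 and comes back at 24. Reduction with iBu2AlH (CH2Cl2, −78 °C) would give 15-[(tert-butyldiphenylsilyl)oxy]labda-7,13E-dien-17-ol F17, and MnO2 would oxidise it to 15-[(tert-butyldiphenylsilyl)oxy]labda-7,13E-dien-17-al F18. Pinnick oxidation (NaClO2, NaH2PO4, 2-methylbut-2-ene, tBuOH/H2O) would give 15-[(tert-butyldiphenylsilyl)oxy]labda-7,13E-dien-17-oic acid F19, and Bu4NF in THF would then give 24.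

**Further compounds**

F1 | step 9 | geranyl 4-methoxybenzyl ether | CC(C)=CCC/C(C)=C/COCc1ccc(OC)cc1
F2 | step 9 | racemic 6,7-epoxide of F1 | CC1(C)OC1CC/C(C)=C/COCc1ccc(OC)cc1
F3 | step 9 | (E)-6-[(4-methoxybenzyl)oxy]-4-methylhex-4-enal | O=CCC/C(C)=C/COCc1ccc(OC)cc1
F4 | step 9 | trimethylsilyl ether of F5 (not isolated) | COC(=O)C(C)(C)[C@@H](O[Si](C)(C)C)CC/C(C)=C/COCc1ccc(OC)cc1
F5 | step 9 | methyl (3S,6E)-3-hydroxy-8-[(4-methoxybenzyl)oxy]-2,2,6-trimethyloct-6-enoate | COC(=O)C(C)(C)[C@@H](O)CC/C(C)=C/COCc1ccc(OC)cc1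
F6 | step 9 | methyl (3S,6E)-8-[(4-methoxybenzyl)oxy]-2,2,6-trimethyl-3-[(triethylsilyl)oxy]oct-6-enoate | COC(=O)C(C)(C)[C@@H](O[Si](CC)(CC)CC)CC/C(C)=C/COCc1ccc(OC)cc1
F7 | step 9 | (3S,6E)-8-[(4-methoxybenzyl)oxy]-2,2,6-trimethyl-3-[(triethylsilyl)oxy]oct-6-en-1-ol | OCC(C)(C)[C@@H](O[Si](CC)(CC)CC)CC/C(C)=C/COCc1ccc(OC)cc1
F8 | step 9 | (3S,6E)-8-[(4-methoxybenzyl)oxy]-2,2,6-trimethyl-3-[(triethylsilyl)oxy]oct-6-enal | O=CC(C)(C)[C@@H](O[Si](CC)(CC)CC)CC/C(C)=C/COCc1ccc(OC)cc1
F9 | step 9 | ethyl (2E,4E,7S,10E)-12-[(4-methoxybenzyl)oxy]-6,6,10-trimethyl-7-[(triethylsilyl)oxy]dodeca-2,4,10-trienoate | CCOC(=O)/C=C/C=C/C(C)(C)[C@@H](O[Si](CC)(CC)CC)CC/C(C)=C/COCc1ccc(OC)cc1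
F10 | step 9 | ethyl (2E,4E,7S,10E)-12-hydroxy-6,6,10-trimethyl-7-[(triethylsilyl)oxy]dodeca-2,4,10-trienoate | CCOC(=O)/C=C/C=C/C(C)(C)[C@@H](O[Si](CC)(CC)CC)CC/C(C)=C/CO
F11 | step 9 | ethyl (2E,4E,7S,10E)-6,6,10-trimethyl-12-oxo-7-[(triethylsilyl)oxy]dodeca-2,4,10-trienoate | CCOC(=O)/C=C/C=C/C(C)(C)[C@@H](O[Si](CC)(CC)CC)CC/C(C)=C/C=O
F12 | step 9 | ethyl 11-oxo-3β-[(triethylsilyl)oxy]drim-6-en-12-oate (drimane numbering; 5α-H, 8α-H, 9α-H, 10β-methyl) | O=C[C@H]1[C@@H](C(=O)OCC)C=C[C@H]2C(C)(C)[C@@H](O[Si](CC)(CC)CC)CC[C@]12C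
F13 | step 9 | ethyl 3β-[(triethylsilyl)oxy]-13,14,15,16-tetranorlabda-6,11-dien-17-oate | C=C[C@H]1[C@@H](C(=O)OCC)C=C[C@H]2C(C)(C)[C@@H](O[Si](CC)(CC)CC)CC[C@]12C
F14 | step 9 | B-alkyl-9-borabicyclo[3.3.1]nonane from F13, boron on C12 (not isolated) | C1CCC2CCCC1B2CC[C@H]1[C@@H](C(=O)OCC)C=C[C@H]2C(C)(C)[C@@H](O[Si](CC)(CC)CC)CC[C@]12C
F15 | step 9 | (E)-tert-butyl[(3-iodobut-2-en-1-yl)oxy]diphenylsilane | C/C(I)=C\CO[Si](c1ccccc1)(c1ccccc1)C(C)(C)C
F16 | step 4 | methyl (6E,10E)-12-[(tert-butyldiphenylsilyl)oxy]-2,2,6,10-tetramethyl-3-oxododeca-6,10-dienoate | COC(=O)C(C)(C)C(=O)CC/C(C)=C/CC/C(C)=C/CO[Si](c1ccccc1)(c1ccccc1)C(C)(C)C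
F17 | step 15 | 15-[(tert-butyldiphenylsilyl)oxy]labda-7,13E-dien-17-ol | C/C(=C\CO[Si](c1ccccc1)(c1ccccc1)C(C)(C)C)CC[C@H]1C(CO)=CC[C@H]2C(C)(C)CCC[C@]12C
F18 | step 15 | 15-[(tert-butyldiphenylsilyl)oxy]labda-7,13E-dien-17-al | C/C(=C\CO[Si](c1ccccc1)(c1ccccc1)C(C)(C)C)CC[C@H]1C(C=O)=CC[C@H]2C(C)(C)CCC[C@]12C
F19 | step 15 | 15-[(tert-butyldiphenylsilyl)oxy]labda-7,13E-dien-17-oic acid | C/C(=C\CO[Si](c1ccccc1)(c1ccccc1)C(C)(C)C)CC[C@H]1C(C(=O)O)=CC[C@H]2C(C)(C)CCC[C@]12C
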